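The numbers in the tables were computed with constants of no real substance; noise was put on by code.

The flask asked about holds 0.500 of the reagent charge of Thursday's run at the same ratio of phases, so the question is what that ratio does to the rate of product.

in all of them: starting material 0.10 M
- Thursday's: reagent in the second phase 2.6 equiv; run made earlier
- flask: reagent in the second phase 1.30 equiv; time 40 h; volume of the second phase over the first 2.0

Thursday's run (percent of the starting material charged)

| time / h | product / % | starting material / % |
|---|---|---|
| 1.00 | 2 | 76 |
| 1.33 | 0 | 75 |
| 2.00 | 5 | 63 |
| 3.00 | 6 | 55 |
| 5.00 | 12 | 31 |
| 8.00 | 18 | 22 |
| 12.0 | 29 | 13 |

(each reading ± 2 percentage points)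

1. product at 40 h, in percent of the starting material charged
2. part of the starting material charged that has reacted at 40 h

- in the second phase: reagent in the second phase; everything else is in the first
- charges count per volume of the first phase; a concentration in a rate is the amount of a species over the volume of its own phase; every rate counts per litre of the first phase
- the analysis behind the earlier runs scatters by 2 percentage points, standard deviation
- the earlier runs hold the two phases in the same ratio of volumes as the flask asked about

In Thursday's run the starting material goes at 0.150 /h of its charge over the first 3.00 h, and at 0.0225 /h between 8.00 h and 12.0 h, slower by a factor of 6.67. The product rate does not follow: it reads 0.0240 /h up to 5.00 h and 0.0243 /h after it, about the same. The unseen part meanwhile reads 57.0% and then 58.0%, two sums that a scatter of 2 percentage points on each reading cannot tell apart.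

The reckoning here assumes that the product rate scales with the reagent charge. That gives the steady product rate of this flask, 0.0121 /h of the charge, for as long as starting material lasts. Thursday's proportional loss, repeated once, leaves 1.69% at 24.0 h. That gives 29.0% of product and 99.9% reacted by 40 h.

The forecast says 40% and 87%, and it reads the unseen part so: “so an intermediate lies between them”. The reckoning here stands lower on product and higher on reaction.

The flask gives 25.3% of product, with 98.1% reacted.

    reagent in the reaction phase ⇌ reagent in the second phase, rate k1*([reagent in the reaction phase] - [reagent in the second phase]/K1) per volume of the first phase (partition coefficient = 1.20, kL = 0.110 /h)
    starting material + reagent in the reaction phase → product (k = 2.20 /M/h)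
    2 starting material → homo dimer (k = 1.30 /M/h)

The flask has nearly come to rest: 1.9% of the starting material, the limiting reagent, remains at 40 h, beside 57.7% of the reagent in the second phase. Ten times the time adds 1.9 points of product, reaching 27.2%, with 100% reacted and the homo dimer at 72.8%.

Read at 10 h, the same flask should hold 12.1% of product by the steady rate and 18.3% of starting material by Thursday's proportion. It holds 12.0% and 21.9%.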